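**Plan**

- Numbering and enabling feature: ring carbons are C1 (bears the exocyclic =CH2), C4=C5(Me), C8 (isopropenyl), C9 (OAc), C10=C11 (C18H2OAc on C11) and C14 (OH). The feature that allows the key step is the homoallylic alcohol C9(O)–C8–C(CH3)=CH2 on the 14-membered ring with unsaturation at C10, which is the retron of a [2,3]-Wittig shift of a propargyl (E)-2-methylallyl ether.
- Retrosynthetic cuts, in order: the two acetates and C11–C18 (alkyne borylation, one-carbon homologation); C8–C9 ([2,3]-Wittig contraction of a 17-membered ether); C10≡C11 (ring-closing alkyne metathesis); O–C9 (Williamson); C1–C14 (vinyllithium plus Weinreb amide).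
- Forward order: (E)-geranylacetone is hydroxylated at its terminal (E)-methyl, converted into a 1-alken-2-yllithium (Shapiro) and acylated. CBS reduction, 2-butynyl ether formation and alkyne metathesis give the 17-membered ether. The Wittig shift contracts it to the 14-membered carbocycle, the only ring of the target, and the ring alkyne is then turned into the C10=C11(CH2OAc) unit.
- Stereochemistry: C14 (R) comes from CBS reduction. The C8/C9 relative configuration (anti) comes from the (E)-allyl ether geometry in the envelope transition state, and its absolute sense from a chiral lithium amide. C4=C5 comes from geranylacetone, the ether alkene from the selenium dioxide oxidation, and C10=C11 from syn borylcupration.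

Key step: step 11

Assumption: in step 11 lithium bis(1-phenylethyl)amide is taken as whichever enantiomer leads to the (8R,9R) product; both enantiomers are equally available.

**Route**

Step 1
Reactants: 1 (E)-geranylacetone
Product: 2 (5E,9E)-11-hydroxy-6,10-dimethylundeca-5,9-dien-2-one
Conditions: SeO2 (cat.), t-BuOOH, salicylic acid (cat.), CH2Cl2, 0 °C → rt
Reagents that add atoms: selenium dioxide O=[Se]=O (catalytic oxygen carrier); tert-butyl hydroperoxide CC(C)(C)OO (terminal oxidant)
Why: Sharpless SeO2/TBHP allylic oxidation (ene reaction, then [2,3] shift) should hydroxylate the (E)-methyl of the terminal, most electron-rich trisubstituted alkene, which fixes the (E)-2-methylallyl alcohol geometry needed for the key step.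

Step 2
Reactants: 2 (5E,9E)-11-hydroxy-6,10-dimethylundeca-5,9-dien-2-one
Product: 3 (5E,9E)-11-[(tert-butyldimethylsilyl)oxy]-6,10-dimethylundeca-5,9-dien-2-one
Conditions: TBSCl, imidazole, DMF, 0 °C → rt
Reagents that add atoms: tert-butyldimethylsilyl chloride CC(C)(C)[Si](C)(C)Cl
Why: Silyl ether formation masks the primary allylic alcohol against the organolithium chemistry that follows.

Step 3
Reactants: 3 (5E,9E)-11-[(tert-butyldimethylsilyl)oxy]-6,10-dimethylundeca-5,9-dien-2-one
Product: 4 trisylhydrazone of ketone 3 (E at C=N)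
Conditions: 2,4,6-triisopropylbenzenesulfonyl hydrazide, THF, rt
Reagents that add atoms: 2,4,6-triisopropylbenzenesulfonyl hydrazide NNS(=O)(=O)c1c(C(C)C)cc(C(C)C)cc1C(C)C
Why: Hydrazone condensation of a methyl ketone should give the E isomer (sulfonamide nitrogen syn to the methyl group), the substrate required for a regioselective Shapiro reaction.

Step 4
Reactants: 5 N-methoxy-N-methylacetamide; 6 1-bromobut-2-yne
Product: 7 N-methoxy-N-methylhex-4-ynamide
Conditions: LDA, THF, –78 °C; then 6, –78 → –30 °C
Reagents that add atoms: none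
Why: Alkylation of the lithium amide enolate with a reactive propargylic bromide (SN2) should give the methyl-capped alkynyl Weinreb amide, which serves the later acylation and the alkyne metathesis alike.

Step 5
Reactants: 4 trisylhydrazone of ketone 3; 7 N-methoxy-N-methylhex-4-ynamide
Product: 9 enone (10E,14E)-16-[(tert-butyldimethylsilyl)oxy]-11,15-dimethyl-7-methylidenehexadeca-10,14-dien-2-yn-6-one, via vinyllithium 8 (not isolated)
Conditions: n-BuLi (2.1 equiv), THF, –78 → 0 °C; then 7, –78 °C; aq. NH4Cl
Reagents that add atoms: none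
Why: In the Shapiro reaction, deprotonation at N–H and at the syn methyl group followed by loss of sulfinate and N2 gives the 1-alken-2-yllithium, and the Weinreb ketone synthesis stops at the ketone through the chelated tetrahedral intermediate, forming the C1–C14 bond.

Step 6
Reactants: 9 enone
Product: 10 (6R,10E,14E)-16-[(tert-butyldimethylsilyl)oxy]-11,15-dimethyl-7-methylidenehexadeca-10,14-dien-2-yn-6-ol
Conditions: (S)-Me-CBS oxazaborolidine (0.5 equiv), catecholborane, toluene, –78 °C
Reagents that add atoms: none
Why: In the Corey–Bakshi–Shibata reduction the α-branched alkenyl group acts as the large substituent, so the (S)-catalyst should deliver hydride to the face that gives the (R)-carbinol (C14 of the target) by 1,2-reduction, with catecholborane at –78 °C leaving alkenes and alkyne untouched.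

Step 7
Reactants: 10 (R)-allylic alcohol
Product: 11 (6R,10E,14E)-6,16-bis[(tert-butyldimethylsilyl)oxy]-11,15-dimethyl-7-methylidenehexadeca-10,14-dien-2-yne
Conditions: TBSOTf, 2,6-lutidine, CH2Cl2, –78 °C
Reagents that add atoms: tert-butyldimethylsilyl triflate CC(C)(C)[Si](C)(C)OS(=O)(=O)C(F)(F)F
Why: Silylation with the reactive silyl triflate should protect the hindered secondary allylic alcohol without touching the stereocentre.

Step 8
Reactants: 11 bis-silyl ether
Product: 12 (2E,6E,11R)-11-[(tert-butyldimethylsilyl)oxy]-2,6-dimethyl-10-methylidenehexadeca-2,6-dien-14-yn-1-ol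
Conditions: HF·pyridine, pyridine, THF, 0 °C
Reagents that add atoms: none
Why: Buffered fluoride desilylation should cleave the unhindered primary allylic silyl ether much faster than the secondary one flanked by the 1,1-disubstituted alkene (steric differentiation of silyl ethers).

Step 9
Reactants: 12 primary allylic alcohol; 6 1-bromobut-2-yne
Product: 13 (6R,10E,14E)-16-(but-2-yn-1-yloxy)-6-[(tert-butyldimethylsilyl)oxy]-11,15-dimethyl-7-methylidenehexadeca-10,14-dien-2-yne
Conditions: NaH, THF/DMF, 0 °C; then 6, Bu4NI (cat.), rt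
Reagents that add atoms: none
Why: Williamson etherification of the primary allylic alkoxide with a propargylic bromide (SN2) installs C9 and the ether oxygen bridge.

Step 10
Reactants: 13 diyne ether
Product: 14 17-membered ether (3E,7E,12R)-12-[(tert-butyldimethylsilyl)oxy]-3,7-dimethyl-11-methylidene-1-oxacycloheptadeca-3,7-dien-15-yne
Conditions: [Mo(≡CC6H4-4-OMe)(OSiPh3)3] (5–10 mol%), 5 Å MS, toluene (2 mM), rt → 60 °C
Reagents that add atoms: none
Why: Ring-closing alkyne metathesis with a molybdenum alkylidyne is driven by loss of but-2-yne (taken up by the sieves), leaves alkenes, silyl ethers and propargyl ethers alone, and should close the large ring at C10≡C11 under high dilution.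

Step 11
Reactants: 14 17-membered propargyl (E)-2-methylallyl ether
Product: 16 14-membered alkynol (4E,8R,9R,14R)-14-[(tert-butyldimethylsilyl)oxy]-5-methyl-1-methylidene-8-(prop-1-en-2-yl)cyclotetradec-4-en-10-yn-9-ol (plan numbering), via C9-lithiated ether 15 (not isolated)
Conditions: C2-symmetric bis(1-phenylethyl)amine (enantiomer appropriate to the required 8R,9R configuration), n-BuLi, THF, –78 → –25 °C; aq. NH4Cl
Reagents that add atoms: none
Why: The amide removes a propargylic α-oxy proton at C9 and the carbanion bonds to C8 through a five-membered envelope transition state while the O–CH2 bond breaks and the double bond moves into the isopropenyl position, a [2,3]-Wittig rearrangement that is known as a ring contraction of macrocyclic propargyl allyl ethers, also with this chiral amide. The 14-membered carbocycle arises by sigmatropic contraction of the 17-membered ether: C8–C9 forms inside the ring and the oxygen, its CH2 and the methyl-bearing carbon leave the ring, so no end-to-end cyclisation is involved. The relative configuration at C8/C9 follows from the (E)-alkene and the envelope with the alkynyl group exo, which places C9–O anti to C8–C7 along C10–C9–C8–isopropenyl. The absolute sense is set by the chiral amide, which distinguishes the two C9 protons (diastereotopic because of C14) and stays associated with the lithium during the fast shift. Site selectivity for C9–H over the allylic O–CH2 and the C12 protons rests on the higher acidity of the propargylic α-oxy position, and the low temperature disfavours the [1,2] shift. Because C14 is already fixed, any (8S,9S) product is a diastereomer and should be removable by chromatography.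

Step 12
Reactants: 16 14-membered alkynol
Product: 17 alkenyl boronate (4E,8R,9S,10Z,14R)-14-[(tert-butyldimethylsilyl)oxy]-5-methyl-1-methylidene-8-(prop-1-en-2-yl)-11-(4,4,5,5-tetramethyl-1,3,2-dioxaborolan-2-yl)cyclotetradeca-4,10-dien-9-ol (plan numbering)
Conditions: B2pin2, CuCl (10 mol%), PCy3 (12 mol%), NaOt-Bu (15 mol%), MeOH (2 equiv), toluene, rt
Reagents that add atoms: bis(pinacolato)diboron CC1(C)OB(OC1(C)C)B1OC(C)(C)C(C)(C)O1
Why: In the copper-catalysed formal hydroboration, Cu–Bpin adds syn across the alkyne with boron on C11 (distal to the propargylic oxygen and to the branched C9) and methanol protonates C10, which should give the ring-cis alkene with H on C10 while the unactivated alkenes stay inert.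

Step 13
Reactants: 17 alkenyl boronate
Product: 19 diol (4E,8R,9S,10E,14R)-14-[(tert-butyldimethylsilyl)oxy]-11-(hydroxymethyl)-5-methyl-1-methylidene-8-(prop-1-en-2-yl)cyclotetradeca-4,10-dien-9-ol (plan numbering), via allylic boronate 18 (not isolated)
Conditions: BrCH2Cl, n-BuLi, THF, –78 °C → rt; then NaOH, H2O2, THF/H2O, 0 °C
Reagents that add atoms: bromochloromethane ClCBr; hydrogen peroxide OO
Why: Matteson homologation (boron ate complex, 1,2-shift of the alkenyl group with retention of alkene geometry) inserts C18 between C11 and boron, and alkaline peroxide oxidation of the allylic boronate should give the primary allylic alcohol without allylic transposition; the C9 alkoxide is trans to boron across the alkene and cannot chelate it.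

Step 14
Reactants: 19 diol
Product: 20 diacetate (4E,8R,9S,10E,14R)-9-acetoxy-11-(acetoxymethyl)-14-[(tert-butyldimethylsilyl)oxy]-5-methyl-1-methylidene-8-(prop-1-en-2-yl)cyclotetradeca-4,10-diene (plan numbering)
Conditions: Ac2O, pyridine, DMAP (cat.), CH2Cl2, 0 °C → rt
Reagents that add atoms: acetic anhydride CC(=O)OC(C)=O
Why: DMAP-catalysed acylation esterifies the primary and the secondary allylic alcohol while C14 remains silylated.

Step 15
Reactants: 20 diacetate
Product: 21 target (4E,8R,9S,10E,14R)-9-acetoxy-11-(acetoxymethyl)-5-methyl-1-methylidene-8-(prop-1-en-2-yl)cyclotetradeca-4,10-dien-14-ol (plan numbering)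
Conditions: HF·pyridine, pyridine, THF, 0 °C → rt
Reagents that add atoms: none
Why: Fluoride desilylation under buffered, non-basic conditions should free the C14 alcohol without cleavage or migration of the allylic acetates.

**Compound list**

1 | (E)-geranylacetone, (5E)-6,10-dimethylundeca-5,9-dien-2-one (commercial E isomer) | CC(=O)CC/C=C(\C)CCC=C(C)C | starting material
2 | (5E,9E)-11-hydroxy-6,10-dimethylundeca-5,9-dien-2-one | CC(=O)CC/C=C(\C)CC/C=C(\C)CO | intermediate
3 | (5E,9E)-11-[(tert-butyldimethylsilyl)oxy]-6,10-dimethylundeca-5,9-dien-2-one | CC(=O)CC/C=C(\C)CC/C=C(\C)CO[Si](C)(C)C(C)(C)C | intermediate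
4 | 2,4,6-triisopropylbenzenesulfonyl hydrazone of 3 (E at C=N) | C/C(CC/C=C(\C)CC/C=C(\C)CO[Si](C)(C)C(C)(C)C)=N\NS(=O)(=O)c1c(C(C)C)cc(C(C)C)cc1C(C)C | intermediate
5 | N-methoxy-N-methylacetamide | CC(=O)N(C)OC | starting material
6 | 1-bromobut-2-yne | CC#CCBr | starting material
7 | N-methoxy-N-methylhex-4-ynamide | CC#CCCC(=O)N(C)OC | intermediate
8 | (5E,9E)-11-[(tert-butyldimethylsilyl)oxy]-6,10-dimethylundeca-1,5,9-trien-2-yllithium | [Li]C(=C)CC/C=C(\C)CC/C=C(\C)CO[Si](C)(C)C(C)(C)C | intermediate
9 | (10E,14E)-16-[(tert-butyldimethylsilyl)oxy]-11,15-dimethyl-7-methylidenehexadeca-10,14-dien-2-yn-6-one | C=C(CC/C=C(\C)CC/C=C(\C)CO[Si](C)(C)C(C)(C)C)C(=O)CCC#CC | intermediate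
10 | (6R,10E,14E)-16-[(tert-butyldimethylsilyl)oxy]-11,15-dimethyl-7-methylidenehexadeca-10,14-dien-2-yn-6-ol | C=C(CC/C=C(\C)CC/C=C(\C)CO[Si](C)(C)C(C)(C)C)[C@H](O)CCC#CC | intermediate
11 | (6R,10E,14E)-6,16-bis[(tert-butyldimethylsilyl)oxy]-11,15-dimethyl-7-methylidenehexadeca-10,14-dien-2-yne | C=C(CC/C=C(\C)CC/C=C(\C)CO[Si](C)(C)C(C)(C)C)[C@H](O[Si](C)(C)C(C)(C)C)CCC#CC | intermediate
12 | (2E,6E,11R)-11-[(tert-butyldimethylsilyl)oxy]-2,6-dimethyl-10-methylidenehexadeca-2,6-dien-14-yn-1-ol | C=C(CC/C=C(\C)CC/C=C(\C)CO)[C@H](O[Si](C)(C)C(C)(C)C)CCC#CC | intermediate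
13 | (6R,10E,14E)-16-(but-2-yn-1-yloxy)-6-[(tert-butyldimethylsilyl)oxy]-11,15-dimethyl-7-methylidenehexadeca-10,14-dien-2-yne | C=C(CC/C=C(\C)CC/C=C(\C)COCC#CC)[C@H](O[Si](C)(C)C(C)(C)C)CCC#CC | intermediate
14 | (3E,7E,12R)-12-[(tert-butyldimethylsilyl)oxy]-3,7-dimethyl-11-methylidene-1-oxacycloheptadeca-3,7-dien-15-yne (17-membered propargyl allyl ether) | C=C1CC/C=C(\C)CC/C=C(\C)COCC#CCC[C@H]1O[Si](C)(C)C(C)(C)C | intermediate
15 | 14 lithiated at the propargylic O–CH carbon (C9 of the plan numbering) | C=C1CC/C=C(\C)CC/C=C(\C)COC([Li])C#CCC[C@H]1O[Si](C)(C)C(C)(C)C | intermediate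
16 | (4E,8R,9R,14R)-14-[(tert-butyldimethylsilyl)oxy]-5-methyl-1-methylidene-8-(prop-1-en-2-yl)cyclotetradec-4-en-10-yn-9-ol (plan numbering) | C=C1CC/C=C(\C)CC[C@H](C(=C)C)[C@@H](O)C#CCC[C@H]1O[Si](C)(C)C(C)(C)C | intermediate
17 | (4E,8R,9S,10Z,14R)-14-[(tert-butyldimethylsilyl)oxy]-5-methyl-1-methylidene-8-(prop-1-en-2-yl)-11-(4,4,5,5-tetramethyl-1,3,2-dioxaborolan-2-yl)cyclotetradeca-4,10-dien-9-ol (plan numbering) | C=C1CC/C=C(\C)CC[C@H](C(=C)C)[C@@H](O)/C=C(/B2OC(C)(C)C(C)(C)O2)CC[C@H]1O[Si](C)(C)C(C)(C)C | intermediate
18 | (4E,8R,9S,10Z,14R)-14-[(tert-butyldimethylsilyl)oxy]-5-methyl-1-methylidene-8-(prop-1-en-2-yl)-11-[(4,4,5,5-tetramethyl-1,3,2-dioxaborolan-2-yl)methyl]cyclotetradeca-4,10-dien-9-ol (plan numbering; present as its lithium alkoxide) | C=C1CC/C=C(\C)CC[C@H](C(=C)C)[C@@H](O)/C=C(/CB2OC(C)(C)C(C)(C)O2)CC[C@H]1O[Si](C)(C)C(C)(C)C | intermediate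
19 | (4E,8R,9S,10E,14R)-14-[(tert-butyldimethylsilyl)oxy]-11-(hydroxymethyl)-5-methyl-1-methylidene-8-(prop-1-en-2-yl)cyclotetradeca-4,10-dien-9-ol (plan numbering) | C=C1CC/C=C(\C)CC[C@H](C(=C)C)[C@@H](O)/C=C(/CO)CC[C@H]1O[Si](C)(C)C(C)(C)C | intermediate
20 | (4E,8R,9S,10E,14R)-9-acetoxy-11-(acetoxymethyl)-14-[(tert-butyldimethylsilyl)oxy]-5-methyl-1-methylidene-8-(prop-1-en-2-yl)cyclotetradeca-4,10-diene (plan numbering) | C=C1CC/C=C(\C)CC[C@H](C(=C)C)[C@@H](OC(C)=O)/C=C(/COC(C)=O)CC[C@H]1O[Si](C)(C)C(C)(C)C | intermediate
21 | (4E,8R,9S,10E,14R)-9-acetoxy-11-(acetoxymethyl)-5-methyl-1-methylidene-8-(prop-1-en-2-yl)cyclotetradeca-4,10-dien-14-ol (plan numbering), CNP0077636.1 | C=C1CC/C=C(\C)CC[C@H](C(=C)C)[C@@H](OC(C)=O)/C=C(/COC(C)=O)CC[C@H]1O | target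

**Step count**

Total: 15 steps. Longest linear sequence: 14 steps (1 → 21 through steps 1–3 and 5–15).

**Steps most likely to fail**

Step 11. The chiral amide may discriminate the two C9 protons poorly on the flexible 17-membered ring, or be mismatched with the C14 centre, so that both anti diastereomers form in similar amounts. The fallback gives up reagent control and separates covalent derivatives instead. Starting from 14, n-BuLi in THF–pentane at –78 °C would give 16 together with the (8S,9S,14R)-alkynol F1. The mixture would be esterified with (S)-O-methylmandelic acid (DCC, DMAP) to the (S)-O-methylmandelate of 16 F2 and the (S)-O-methylmandelate of the diastereomer F3. These differ at the carbon next to the new ester and should separate on silica. Methanolysis of F2 (K2CO3, MeOH) would return to the route at 16.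

Step 13. The C9 alkoxide and the hindered, 1,1-disubstituted alkenyl boron centre may slow ate-complex formation, leading to incomplete or double homologation and protodeboronation. The fallback replaces the boron-to-carbon migration by a palladium coupling. Starting from 17, iododeboronation with NaOH and I2 in THF/water (retention of alkene geometry) would give the alkenyl iodide F4. Stille hydroxymethylation with (tributylstannyl)methanol and Pd(PPh3)4 in dioxane at 90 °C would then form C11–C18 and return to the route at 19.

Step 5. The vinyllithium may be lost by protonation (by THF during nitrogen extrusion or by enolisation of the Weinreb amide), and deprotonation of the hydrazone may not be fully regioselective, so the coupling could stall. The fallback moves the C1–C14 bond formation to a chromium-mediated addition. Starting from 3, kinetic enolisation (LDA, THF, –78 °C) and trapping with PhNTf2 would give the 1-alken-2-yl triflate F5. Nozaki–Hiyama–Kishi coupling (CrCl2, cat. NiCl2, DMF) with hex-4-ynal F6, made from commercial hex-4-yn-1-ol by Dess–Martin oxidation, would give the racemic allylic alcohol F7. Dess–Martin oxidation of F7 would return to the route at 9.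

**Further compounds**

F1 | step 11 | (4E,8S,9S,14R)-14-[(tert-butyldimethylsilyl)oxy]-5-methyl-1-methylidene-8-(prop-1-en-2-yl)cyclotetradec-4-en-10-yn-9-ol (plan numbering) | C=C1CC/C=C(\C)CC[C@@H](C(=C)C)[C@H](O)C#CCC[C@H]1O[Si](C)(C)C(C)(C)C
F2 | step 11 | (S)-2-methoxy-2-phenylacetate of 16 | C=C1CC/C=C(\C)CC[C@H](C(=C)C)[C@@H](OC(=O)[C@@H](OC)c2ccccc2)C#CCC[C@H]1O[Si](C)(C)C(C)(C)C
F3 | step 11 | (S)-2-methoxy-2-phenylacetate of F1 | C=C1CC/C=C(\C)CC[C@@H](C(=C)C)[C@H](OC(=O)[C@@H](OC)c2ccccc2)C#CCC[C@H]1O[Si](C)(C)C(C)(C)C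
F4 | step 13 | (4E,8R,9R,14R)-14-[(tert-butyldimethylsilyl)oxy]-11-iodo-5-methyl-1-methylidene-8-(prop-1-en-2-yl)cyclotetradeca-4,10-dien-9-ol with iodine trans to C9 (plan numbering) | C=C1CC/C=C(\C)CC[C@H](C(=C)C)[C@@H](O)/C=C(/I)CC[C@H]1O[Si](C)(C)C(C)(C)C
F5 | step 5 | (5E,9E)-11-[(tert-butyldimethylsilyl)oxy]-6,10-dimethylundeca-1,5,9-trien-2-yl trifluoromethanesulfonate | C=C(OS(=O)(=O)C(F)(F)F)CC/C=C(\C)CC/C=C(\C)CO[Si](C)(C)C(C)(C)C
F6 | step 5 | hex-4-ynal | CC#CCCC=O
F7 | step 5 | (10E,14E)-16-[(tert-butyldimethylsilyl)oxy]-11,15-dimethyl-7-methylidenehexadeca-10,14-dien-2-yn-6-ol (racemic at C6) | C=C(CC/C=C(\C)CC/C=C(\C)CO[Si](C)(C)C(C)(C)C)C(O)CCC#CC
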